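1. Count the turnovers of the free catalyst: left-handed product made per free catalyst charged and per hour.

| flask | left-handed substrate | right-handed substrate | solid reagent | free catalyst | racemization catalyst | remark | time |
|---|---|---|---|---|---|---|---|
| west | 0.20 M | 0.20 M | 4 equiv | 13 mol% | 1.2 mol% | run made earlier |  |
| north-east | 0.20 M | 0.20 M | 4 equiv | 13 mol% | 1.9 mol% | run made earlier |  |
| flask | 0.20 M | 0.20 M | 4.00 equiv | 13 mol% | 2.5 mol% |  | 1.0 h |

| run | time / min | left-handed substrate / % | right-handed substrate / % | left-handed product / % |
|---|---|---|---|---|
| west | 5.00 | 47 | 50 | 1 |
| west | 15.0 | 45 | 49 | 8 |
| west | 25.0 | 44 | 44 | 10 |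
| west | 40.0 | 40 | 43 | 17 |
| west | 60.0 | 37 | 41 | 26 |
| west | 80.0 | 30 | 36 | 34 |
| north-east | 5.00 | 49 | 49 | 5 |
| north-east | 15.0 | 48 | 45 | 6 |
| north-east | 25.0 | 44 | 48 | 10 |
| north-east | 40.0 | 39 | 45 | 17 |
| north-east | 60.0 | 35 | 38 | 25 |
| north-east | 80.0 | 28 | 38 | 34 |

(readings scatter by 1.5 percentage points)

- free catalyst is single-handed; left-handed substrate and right-handed substrate are mirror images of each other, charged as a racemate, each of them at the stated concentration
- solid, in amounts per volume of the solution: solid reagent
- candidate steps: coupling partner + free catalyst + right-handed substrate -> free catalyst + right-handed product; 2 racemization catalyst -> spent catalyst; solid reagent <-> coupling partner; left-handed substrate + racemization catalyst <-> right-handed substrate + racemization catalyst; coupling partner + free catalyst + left-handed substrate -> free catalyst + left-handed product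
- at the start none of the solid reagent is in solution
- an excess is the difference of the two amounts in percent of their sum
- an excess is below zero if the other one leads

- part of the left-handed substrate and right-handed substrate charged together that has reacted at 1.0 h
- excess of left-handed product over right-handed product in the product at 1.0 h
- excess of right-handed substrate over left-handed substrate among what is left of the two at 1.0 h

2. First instants: none of the solid reagent is in solution at the start, so the coupling partner has to dissolve before any coupling runs. I find the left-handed product at 1% in the west run and 5% in the north-east run at 5.00 min, and with a scatter of 1.5 percentage points I can't read a lag from that.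

3. Middle: at 40.0 min the two runs read left-handed product at 17% and 17%, despite 1.2 mol% against 1.9 mol% of racemization catalyst, so I take the coupling as indifferent to that charge.

4. End: at 80.0 min the west run reads left-handed product at 34%, which gives 3.92 h⁻¹, my turnover frequency, the left-handed product made per free catalyst charged and per hour, on average over that run. What is about to matter is the lead of the right-handed substrate, which I read as 6 points and 10 points at that time, against 3 points and 6 points at 40.0 min.

5. My own count for the flask, at 13 mol% of free catalyst over 1.0 h, gives 25.5% of left-handed product.

6. The forecast says 26% reacted (23% to 29%), an excess of left-handed product of 95% (85% to 99.5%) and an excess of right-handed substrate of 4% (1.5% to 8%), with the early curve “consistent with the coupling partner being fed slowly from the solid”.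

7. The flask gives 26.9% reacted, an excess of left-handed product of 95.0% and an excess of right-handed substrate of 5.56%, each within the forecast's range.

    coupling partner + free catalyst + right-handed substrate → free catalyst + right-handed product (k = 0.0460 M⁻² s⁻¹)
    2 racemization catalyst → spent catalyst (k = 1.60 M⁻¹ s⁻¹)
    solid reagent ⇌ coupling partner, rate k3*(cs3 - [coupling partner]) while solid is left; crystals form when [coupling partner] > cs3 (solubility = 17.0 mM, k = 0.00230 s⁻¹)
    left-handed substrate + racemization catalyst ⇌ right-handed substrate + racemization catalyst, rate k4*[racemization catalyst]*[left-handed substrate] forward; the back reaction follows from the equilibrium constant (k = 8.50 M⁻¹ s⁻¹)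
    coupling partner + free catalyst + left-handed substrate → free catalyst + left-handed product (k = 1.90 M⁻² s⁻¹)

8. The left-handed product in the flask stands at 26.2% after 1.00 h, which is 4.03 h⁻¹ per free catalyst charged, against my 3.92 h⁻¹. In the flask the coupling partner is made 1.01 times as fast as it is used at 0.488 h and 1.01 times at 1.00 h, a quasi-steady state with [coupling partner] at 0.00416 M at the end.

9. For the neighbour flask with 5.2 mol% of free catalyst, 3.92 h⁻¹ gives 10.2% of left-handed product. The computed neighbour flask has 20.3% reacted, of which 19.8% is left-handed product, and that is 7.61 h⁻¹, twice my turnover frequency, with [coupling partner] at 0.00717 M.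

(The data are calculated from invented constants, noise included.)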